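# Plakortone L through a ketal-triggered Prins cyclisation that ends in lactonisation

## The problem

Plakortone L is a cis-fused tetrahydrofuro[3,2-b]furan-2-one. A γ-lactone (C1 carbonyl, C2 methylene, C3, C4, lactone oxygen) and a tetrahydrofuran (ether oxygen, C3, C4, C5 methylene, C6) share the C3–C4 bond. C6 carries a methyl group and an unbranched 12-phenyldodecyl chain (C7–C18).

There are three stereocentres: C3 (the only CH), C4 (methyl and lactone oxygen) and C6 (methyl and chain). Read from the structure, the target is (3aS,5S,6aS); H-3, the C4 methyl group and the chain lie on one face, the lactone ring and the C6 methyl group on the other.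

C3 can control C4, because two five-membered rings can only be fused cis. C6 is the hard centre: it is separated from C4 by a methylene group, and its two carbon substituents, methyl and n-alkyl, are too alike for a reagent to tell apart.

Both ether carbons are tertiary and ionise in strong acid, and the β-alkoxy lactone opens by β-elimination in base, so the late steps must be close to neutral.

The structure offers one lever. C6 has one oxygen, two carbon groups and a methylene neighbour, so it is a ketone carbon in disguise, and it is tied through oxygen to C3, which is an allylic carbinol as soon as C4=C5 is an alkene. C4 is tertiary and sits γ to the C1 carboxyl, so a cation there is caught as the five-membered lactone. If the chain enters as a rod-like alkynyl group, the two substituents at C6 also become unlike in size.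

## Retrosynthesis

**17 ⇒ 15.** No skeletal bond is cut; the C7–C8 single bond of plakortone L (17) is traced back to the triple bond of alkynyl lactone 15. The neighbouring choice, carrying the saturated chain through, would ask a methyl and a methylene group at C6 to differ. With the alkyne, C6 has a methyl group and a linear sp carbon, and the cation that has to form at C6 gains conjugation. The forward step must saturate two π bonds without cleaving the C6–O bond, which is propargylic and then allylic during the reduction.

**15 ⇒ 5 + 12.** Three bonds are cut: O–C6, C5–C6 and the lactone O–C4 bond. Two neighbouring cuts were weighed: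
- Cutting only the lactone leaves a tetrahydrofuran whose two quaternary centres still have to be made.
- Cutting O–C3 (oxa-Michael or carbonylative closure) leaves a 1,3-diol of two tertiary carbinols, each needing its own asymmetric step.

The triple cut returns both quaternary centres to sp2 carbons, C6 to a ketal carbon and C4 to an alkene carbon. What remains is hydroxy ester 5, with one stereocentre, and the achiral ketal 12. The forward reaction must exchange the C3 hydroxyl into the ketal, ionise it, close the ether ring through C5, and let the ester capture C4, with C3 directing both new centres.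

**5 ⇒ 4 ⇒ 1 + 2.** The C2–C3 bond is cut as an acetate aldol of tert-butyl acetate (1) and methacrolein (2). Acetate enolates are the least selective aldol donors, and auxiliary versions need two more steps to reach the tert-butyl ester that the cascade requires. The racemate 4 is therefore made in one step and resolved by asymmetric epoxidation, for which an isopropenyl carbinol is a favourable substrate. The forward demand is a clean separation of the two enantiomers' rates.

**12 ⇒ 10 + 8.** The C8–C9 bond between the alkyne and the chain is cut. Cutting C6–C7 instead (acetylide plus acetyl donor, then ketalisation) would place the ketalisation on the valuable chain fragment. Here the ketal is present from the start as 3,3-dimethoxybut-1-yne (10), made from but-3-yn-2-one (9), and the forward step is an acetylide alkylation with (10-bromodecyl)benzene (8).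

**8 ⇒ 6 + 7.** The aryl–C18 bond is cut; 1,10-dibromodecane (6) and phenylmagnesium bromide (7) are coupled once under copper catalysis. The forward demand is monoarylation, met by an excess of 6.

## Roads not taken

**Alternative 1:** The lactone is traced through a Baeyer–Villiger oxidation to a cyclobutanone and this to a [2+2] cycloaddition. The bonds cut are C2–C3 and a temporary C1–C4 bond, later exchanged for O–C4.

- Forward key step: dichloroketene adds to the enol ether C3=C4 of dihydrofuran A1, tert-butyl{[(2R)-2,4-dimethyl-2,3-dihydrofuran-2-yl]methoxy}diphenylsilane, anti to the silyloxymethyl group. The product is dichlorocyclobutanone A2, (1R,3R,5S)-3-{[tert-butyl(diphenyl)silyl]oxymethyl}-7,7-dichloro-3,5-dimethyl-2-oxabicyclo[3.2.0]heptan-6-one.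
- Merits: every operation is of a known type. The regiochemistry is fixed electronically, the fusion is cis by necessity, and the oxygen is later inserted next to the more substituted C4 with retention.
- Weak points: the C6 quaternary centre must already exist in A1 as one enantiomer, which is a separate asymmetric problem. Facial control rests on methyl against silyloxymethyl at a remote carbon. After A2 come dechlorination, oxidation, desilylation, oxidation to the aldehyde, olefination and hydrogenation.
- Comparison: in reliability step by step this road is better than the chosen one, whose central step is untested. The chosen plan sets against it a longest linear sequence of four steps, the creation of both quaternary centres from one cheap stereocentre, and no separate synthesis of the C6 centre.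

**Alternative 2:** The O–C6 and C7–C8 bonds are cut, so that ring and chain are joined in one palladium-catalysed step.

- Forward key step: diol A3, (3S,4S)-1-[(tert-butyldimethylsilyl)oxy]-4,6-dimethylhept-6-ene-3,4-diol, and bromoalkene A4, [(10E)-11-bromoundec-10-en-1-yl]benzene, react with Pd2(dba)3 (zerovalent palladium), a bisphosphine and NaOtBu. Oxidative addition, alkoxide exchange, syn insertion of C6=C7 into the Pd–O bond and reductive elimination give A5, (2S,3S,5S)-2-[2-(tert-butyldimethylsilyloxy)ethyl]-3,5-dimethyl-5-[(2E)-12-phenyldodec-2-en-1-yl]oxolan-3-ol.
- Merits: it is convergent, the reaction class is established, and the lactone follows by hydrogenation, desilylation and oxidative lactonisation.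
- Weak points: A3 already holds two adjacent stereocentres, one tertiary, which need their own asymmetric chemistry. C6 is formed from a 1,1-disubstituted alkene, where insertion is slower and the selectivity relative to C3 is least secure. A second, tertiary alkoxide is present.
- Comparison: its key step has real precedent and similar convergence, which the chosen plan cannot claim. The chosen plan answers with a precursor that has a single stereocentre and with the lactone formed in the same operation.

**Alternative 3:** The C5–C6 bond is cut as a carbenoid C–H insertion.

- Forward key step: Rh2(OAc)4 (divalent rhodium) decomposes diazoketone A6, methyl (3S)-5-diazo-4-oxo-3-{[(2S)-14-phenyltetradecan-2-yl]oxy}pentanoate. The carbenoid carbon inserts into the tertiary C6–H bond next to the ether oxygen and gives furanone A7, methyl 2-[(2S,5S)-5-methyl-3-oxo-5-(12-phenyldodecyl)oxolan-2-yl]acetate.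
- Merits: insertion into an ether α-C–H bond to form a five-membered ring is favoured and proceeds with retention. The C6 configuration is therefore imported from an enantioenriched secondary alcohol and is secure. In this respect the road is better than the chosen plan, where C6 is predicted and not imported.
- Weak points: the ether between two secondary stereogenic carbons in A6 is hard to make. Oxonium ylide formation at the ether oxygen competes with insertion. A7 still needs a methyl addition at C4 from the correct face, next to an epimerisable C3 and in the presence of an ester, before it can lactonise.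
- Comparison: the chosen plan sets against the secure C6 centre the automatic control of C4 by ring fusion and a much shorter sequence.

Key step: step 6

## Route

Remark: in step 6 only the silyl ether and the mixed ketal are treated as discrete intermediates; the oxocarbenium ion and the C4 cation are transient ions and are described in the mechanism of that step.

**Step 1**
Reactants: 1 tert-butyl acetate; 2 methacrolein (2-methylprop-2-enal)
Product: 4 tert-butyl (3RS)-3-hydroxy-4-methylpent-4-enoate (racemate), via lithium 1-tert-butoxyethenolate 3 (not isolated)
Conditions: LiN(iPr)2 (LDA, 1.05 equiv), THF, −78 °C; then 2, −78 °C; aq. NH4Cl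
Reagents that add atoms: none
Why: Aldol addition of a preformed lithium ester enolate; at −78 °C the enolate adds 1,2 to the enal and the tert-butyl ester resists self-condensation; the carbinol centre forms as the racemate.

**Step 2**
Reactants: 4 tert-butyl (3RS)-3-hydroxy-4-methylpent-4-enoate
Product: 5 tert-butyl (3S)-3-hydroxy-4-methylpent-4-enoate
Conditions: Ti(OiPr)4 (15 mol%), D-(−)-diisopropyl tartrate (20 mol%), tBuOOH (0.6 equiv), 4 Å MS, CH2Cl2, −20 °C; chromatography
Reagents that add atoms: none
Why: Sharpless kinetic resolution of a secondary allylic alcohol; with the D-(−)-tartrate the (3R) enantiomer is epoxidised fast and the (3S) alcohol is left behind, and running past half conversion should leave 5 in high enantiomeric purity; the C3 centre is selected here, not created.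

**Step 3**
Reactants: 6 1,10-dibromodecane (3 equiv); 7 phenylmagnesium bromide
Product: 8 (10-bromodecyl)benzene
Conditions: Li2CuCl4 (3 mol%), THF, 0 °C → rt; excess 6 recovered by distillation
Reagents that add atoms: none
Why: Copper-catalysed Kochi-type coupling of an aryl Grignard reagent with a primary alkyl bromide; the excess of dibromide should hold the reaction at monoarylation.

**Step 4**
Reactants: 9 but-3-yn-2-one
Product: 10 3,3-dimethoxybut-1-yne
Conditions: HC(OMe)3, MeOH, TsOH·H2O (cat.), 0 °C → rt; K2CO3; distillation
Reagents that add atoms: trimethyl orthoformate COC(OC)OC; methanol CO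
Why: Acid-catalysed ketalisation with an orthoester as dehydrating agent; the orthoformate keeps the medium dry and drives the equilibrium to the dimethyl ketal.

**Step 5**
Reactants: 10 3,3-dimethoxybut-1-yne; 8 (10-bromodecyl)benzene
Product: 12 (13,13-dimethoxytetradec-11-yn-1-yl)benzene, via lithium acetylide 11 (not isolated)
Conditions: n-BuLi, THF, −78 °C; then 8, DMPU, −78 °C → rt
Reagents that add atoms: none
Why: SN2 alkylation of a lithium acetylide by a primary bromide in the presence of a dipolar co-solvent; the ketal is inert to the base and keeps the ketone masked.

**Step 6**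
Reactants: 5 tert-butyl (3S)-3-hydroxy-4-methylpent-4-enoate; 12 (13,13-dimethoxytetradec-11-yn-1-yl)benzene
Product: 15 (3aS,5R,6aS)-5,6a-dimethyl-5-(12-phenyldodec-1-yn-1-yl)tetrahydrofuro[3,2-b]furan-2(3H)-one, via trimethylsilyl ether 13 (not isolated), via mixed methyl ketal 14 (not isolated)
Conditions: 5, 2,6-di-tert-butyl-4-methylpyridine (2.5 equiv), Me3SiOTf (1.1 equiv), CH2Cl2, −78 °C; then 12, Me3SiOTf (1.1 equiv), 0.02 M, −78 → −30 °C; aq. NaHCO3
Reagents that add atoms: none
Why: Proposed new method: Me3SiOTf first silylates the C3 hydroxyl (13), silyl ether–ketal exchange with 12 gives mixed ketal 14, and a second ionisation gives the alkynyl-stabilised oxocarbenium ion at C6 (the O–C6 bond); the isopropenyl carbon C5 then adds to C6 (C5–C6) and the tertiary C4 cation is taken by the carbonyl oxygen of the tert-butyl ester (O–C4) with loss of 2-methylpropene. The closest known reaction types are Prins cyclisations of oxocarbenium ions made by this exchange (silyl-modified Sakurai cyclisations and Prins–pinacol syntheses of tetrahydrofurans) and the capture of tertiary cations by tert-butyl esters, as in the halolactonisation of tert-butyl alkenoates; new are the 5-endo mode of the Prins event and its termination by an ester. The tetrahydrofuran closes 5-endo-trig with respect to both the alkene and the C=O+ bond, a strained mode made viable because it leads to a tertiary cation and because the ester carbonyl, placed anti to the forming C5–C6 bond, can assist and then trap irreversibly; the lactone closes 5-exo with respect to the former alkene. C4 is controlled by C3: the arm on C3 reaches C4 only from its own face, so the fusion is cis (6aS). C6 is controlled by the geometry of the oxocarbenium ion together with C3: the slim alkynyl group sits syn to C3 across C=O+, the ring has to twist about O–C6 to gain overlap, the syn group thereby becomes pseudo-axial on the face of the pseudo-axial C3 substituent, and the transition state with hydrogen in that place and the arm pseudo-equatorial puts the alkyne cis to H-3 and the methyl group cis to the arm (5R). The step needs this C6 selectivity and needs ring closure to outrun proton loss, hydride shift and intermolecular ketal–alkene reaction; the size difference between methyl and alkynyl, the hindered base that removes TfOH without touching the ions, low temperature and high dilution are the means.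

**Step 7**
Reactants: 15 (3aS,5R,6aS)-5,6a-dimethyl-5-(12-phenyldodec-1-yn-1-yl)tetrahydrofuro[3,2-b]furan-2(3H)-one
Product: 17 plakortone L, (3aS,5S,6aS)-5,6a-dimethyl-5-(12-phenyldodecyl)tetrahydrofuro[3,2-b]furan-2(3H)-one, via cis-alkene 16 (not isolated)
Conditions: H2 (1 atm), 10% Pd/C, EtOAc, rt
Reagents that add atoms: none
Why: Heterogeneous catalytic hydrogenation of the alkyne to the alkane through the cis-alkene; lactone, ethers and arene are inert under these conditions and no stereocentre is touched (the C5 descriptor changes from R to S only because the priorities change).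

## Compound list

1 | tert-butyl acetate | CC(=O)OC(C)(C)C | starting material
2 | methacrolein (2-methylprop-2-enal) | CC(=C)C=O | starting material
3 | lithium 1-tert-butoxyethenolate | C=C(O[Li])OC(C)(C)C | intermediate
4 | tert-butyl (3RS)-3-hydroxy-4-methylpent-4-enoate (racemate) | CC(=C)C(O)CC(=O)OC(C)(C)C | intermediate
5 | tert-butyl (3S)-3-hydroxy-4-methylpent-4-enoate | CC(=C)[C@@H](O)CC(=O)OC(C)(C)C | intermediate
6 | 1,10-dibromodecane | BrCCCCCCCCCCBr | starting material
7 | phenylmagnesium bromide | Br[Mg]c1ccccc1 | starting material
8 | (10-bromodecyl)benzene | BrCCCCCCCCCCc1ccccc1 | intermediate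
9 | but-3-yn-2-one | CC(=O)C#C | starting material
10 | 3,3-dimethoxybut-1-yne | CC(OC)(OC)C#C | intermediate
11 | (3,3-dimethoxybut-1-yn-1-yl)lithium | CC(OC)(OC)C#C[Li] | intermediate
12 | (13,13-dimethoxytetradec-11-yn-1-yl)benzene | CC(OC)(OC)C#CCCCCCCCCCCc1ccccc1 | intermediate
13 | tert-butyl (3S)-4-methyl-3-[(trimethylsilyl)oxy]pent-4-enoate | CC(=C)[C@@H](O[Si](C)(C)C)CC(=O)OC(C)(C)C | intermediate
14 | tert-butyl (3S)-3-[(2-methoxy-14-phenyltetradec-3-yn-2-yl)oxy]-4-methylpent-4-enoate (both epimers at the ketal carbon) | CC(=C)[C@@H](OC(C)(OC)C#CCCCCCCCCCCc1ccccc1)CC(=O)OC(C)(C)C | intermediate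
15 | (3aS,5R,6aS)-5,6a-dimethyl-5-(12-phenyldodec-1-yn-1-yl)tetrahydrofuro[3,2-b]furan-2(3H)-one | C[C@]1(C#CCCCCCCCCCCc2ccccc2)C[C@]2(C)OC(=O)C[C@@H]2O1 | intermediate
16 | (3aS,5R,6aS)-5,6a-dimethyl-5-[(1Z)-12-phenyldodec-1-en-1-yl]tetrahydrofuro[3,2-b]furan-2(3H)-one | C[C@]1(/C=C\CCCCCCCCCCc2ccccc2)C[C@]2(C)OC(=O)C[C@@H]2O1 | intermediate
17 | plakortone L, (3aS,5S,6aS)-5,6a-dimethyl-5-(12-phenyldodecyl)tetrahydrofuro[3,2-b]furan-2(3H)-one | C[C@]1(CCCCCCCCCCCCc2ccccc2)C[C@]2(C)OC(=O)C[C@@H]2O1 | target

## Step count and risks

Total step count: 7. Longest linear sequence: 4 steps (steps 3, 5, 6, 7; equally steps 4, 5, 6, 7 or steps 1, 2, 6, 7).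

**Step 6 (key step, new method).**
- What may go wrong: the 5-endo closure may be too slow. The oxocarbenium ion is then lost by deprotonation at its methyl group, by return to the ketone, or by intermolecular attack of a second alkene. If the ring closes but the ester is late, a 1,2-hydride shift from C3 to the C4 cation or proton loss from C4 ends the cascade without the lactone. Independently, facial selectivity at C6 may be poor, because it rests on a modest size difference, and the tertiary propargylic ether of the product can re-ionise and epimerise on warming.
- Fallback (known chemistry; sets out from 5 and 8, returns at 15): the rings are built first and the alkyne is introduced last, on the convex face of a bicyclic oxocarbenium ion.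
  - Ozonolysis of 5 (O3, CH2Cl2, −78 °C; Me2S) gives tert-butyl (3S)-3-hydroxy-4-oxopentanoate F1.
  - Barbier addition of 3-bromo-2-methylprop-1-ene with In powder in THF/H2O, which for α-hydroxy ketones runs through the chelate and attacks anti to the ester arm, gives tert-butyl (3S,4S)-3,4-dihydroxy-4,6-dimethylhept-6-enoate F2.
  - Camphorsulfonic acid (cat.) in toluene at 60 °C closes the lactone (4S,5S)-4-hydroxy-5-methyl-5-(2-methylprop-2-en-1-yl)oxolan-2-one F3.
  - A second ozonolysis gives the methyl ketone, which closes onto the cis hydroxyl to the hemiketal (3aS,6aS)-5-hydroxy-5,6a-dimethyltetrahydrofuro[3,2-b]furan-2(3H)-one F4. MeOH with pyridinium p-toluenesulfonate gives the methyl ketal (3aS,6aS)-5-methoxy-5,6a-dimethyltetrahydrofuro[3,2-b]furan-2(3H)-one F5.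
  - Separately, 8 and LiC≡CH·H2NCH2CH2NH2 in DMSO give (dodec-11-yn-1-yl)benzene F6; n-BuLi and Bu3SnCl give tributyl(12-phenyldodec-1-yn-1-yl)stannane F7.
  - BF3·OEt2 in CH2Cl2 at −78 °C ionises F5, and F7 should add to the face that carries H-3 and the C4 methyl group. This gives 15, and the route continues with step 7.

**Step 2.**
- What may go wrong: discrimination between the enantiomers may be poor, since the ester carbonyl can bind titanium and loosen the tartrate complex. High enantiomeric purity would then be reached only at high conversion and low recovery; at best half of the material is lost.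
- Fallback (sets out from 2, returns at 5): an auxiliary acetate aldol. Commercial (S)-2-hydroxy-1,2,2-triphenylethyl acetate is doubly deprotonated (LiN(iPr)2, THF), transmetalated with MgBr2 and added to 2 at about −115 °C. This gives (1S)-2-hydroxy-1,2,2-triphenylethyl (3S)-3-hydroxy-4-methylpent-4-enoate F8. KOH in MeOH/H2O gives (3S)-3-hydroxy-4-methylpent-4-enoic acid F9 and returns the auxiliary diol. O-tert-butyl-N,N'-diisopropylisourea in CH2Cl2 esterifies the acid alone and gives 5.

**Step 4.**
- What may go wrong: conjugate addition of methanol to the unsubstituted ynone terminus may compete with ketalisation, and the low-boiling ketal may be lost by evaporation on isolation.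
- Fallback (sets out from 8, returns at 12; steps 4 and 5 are both replaced): the carbonyl is introduced after the chain. Commercial but-3-yn-2-ol is doubly deprotonated (n-BuLi, THF/DMPU) and alkylated at carbon with 8 to give 14-phenyltetradec-3-yn-2-ol F10. MnO2 in CH2Cl2 gives 14-phenyltetradec-3-yn-2-one F11, which is not volatile and is substituted at the β-carbon. HC(OMe)3, MeOH and TsOH·H2O then give 12.

**Step 7.**
- What may go wrong: hydrogenolysis of the C6–O bond, which is propargylic and then allylic while the triple bond is reduced on palladium, would open the tetrahydrofuran.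
- Fallback (sets out from 15, returns at 17): reduction without a metal surface, by diimide generated from p-toluenesulfonylhydrazide and NaOAc in refluxing dimethoxyethane/H2O, used in excess. It passes through the same alkene 16 and cannot form an allyl–metal species.

## Further compounds

F1 | step 6 | tert-butyl (3S)-3-hydroxy-4-oxopentanoate | CC(=O)[C@@H](O)CC(=O)OC(C)(C)C
F2 | step 6 | tert-butyl (3S,4S)-3,4-dihydroxy-4,6-dimethylhept-6-enoate | C=C(C)C[C@](C)(O)[C@@H](O)CC(=O)OC(C)(C)C
F3 | step 6 | (4S,5S)-4-hydroxy-5-methyl-5-(2-methylprop-2-en-1-yl)oxolan-2-one | C=C(C)C[C@]1(C)OC(=O)C[C@@H]1O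
F4 | step 6 | (3aS,6aS)-5-hydroxy-5,6a-dimethyltetrahydrofuro[3,2-b]furan-2(3H)-one (both C5 epimers) | CC1(O)C[C@]2(C)OC(=O)C[C@@H]2O1
F5 | step 6 | (3aS,6aS)-5-methoxy-5,6a-dimethyltetrahydrofuro[3,2-b]furan-2(3H)-one (both C5 epimers) | COC1(C)C[C@]2(C)OC(=O)C[C@@H]2O1
F6 | step 6 | (dodec-11-yn-1-yl)benzene | C#CCCCCCCCCCCc1ccccc1
F7 | step 6 | tributyl(12-phenyldodec-1-yn-1-yl)stannane | CCCC[Sn](CCCC)(CCCC)C#CCCCCCCCCCCc1ccccc1
F8 | step 2 | (1S)-2-hydroxy-1,2,2-triphenylethyl (3S)-3-hydroxy-4-methylpent-4-enoate | CC(=C)[C@@H](O)CC(=O)O[C@@H](c1ccccc1)C(O)(c1ccccc1)c1ccccc1
F9 | step 2 | (3S)-3-hydroxy-4-methylpent-4-enoic acid | CC(=C)[C@@H](O)CC(=O)O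
F10 | step 4 | 14-phenyltetradec-3-yn-2-ol (racemate) | CC(O)C#CCCCCCCCCCCc1ccccc1
F11 | step 4 | 14-phenyltetradec-3-yn-2-one | CC(=O)C#CCCCCCCCCCCc1ccccc1
F0 | step 7 | none | none
A1 | alternative 1 | tert-butyl{[(2R)-2,4-dimethyl-2,3-dihydrofuran-2-yl]methoxy}diphenylsilane | C[C@]1(CO[Si](c2ccccc2)(c2ccccc2)C(C)(C)C)CC(C)=CO1
A2 | alternative 1 | (1R,3R,5S)-3-{[tert-butyl(diphenyl)silyl]oxymethyl}-7,7-dichloro-3,5-dimethyl-2-oxabicyclo[3.2.0]heptan-6-one | C[C@]1(CO[Si](c3ccccc3)(c3ccccc3)C(C)(C)C)C[C@]2(C)C(=O)C(Cl)(Cl)[C@@H]2O1
A3 | alternative 2 | (3S,4S)-1-[(tert-butyldimethylsilyl)oxy]-4,6-dimethylhept-6-ene-3,4-diol | C=C(C)C[C@](C)(O)[C@H](CCO[Si](C)(C)C(C)(C)C)O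
A4 | alternative 2 | [(10E)-11-bromoundec-10-en-1-yl]benzene | Br/C=C/CCCCCCCCCc1ccccc1
A5 | alternative 2 | (2S,3S,5S)-2-[2-(tert-butyldimethylsilyloxy)ethyl]-3,5-dimethyl-5-[(2E)-12-phenyldodec-2-en-1-yl]oxolan-3-ol | C[C@]1(C/C=C/CCCCCCCCCc2ccccc2)C[C@](C)(O)[C@H](CCO[Si](C)(C)C(C)(C)C)O1
A6 | alternative 3 | methyl (3S)-5-diazo-4-oxo-3-{[(2S)-14-phenyltetradecan-2-yl]oxy}pentanoate | C[C@@H](CCCCCCCCCCCCc1ccccc1)O[C@@H](CC(=O)OC)C(=O)C=[N+]=[N-]
A7 | alternative 3 | methyl 2-[(2S,5S)-5-methyl-3-oxo-5-(12-phenyldodecyl)oxolan-2-yl]acetate | C[C@]1(CCCCCCCCCCCCc2ccccc2)CC(=O)[C@H](CC(=O)OC)O1
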